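**Retrosynthetic overview**
1. Target 9 ⇒ enone Cα=Cβ bond: Claisen–Schmidt condensation of chroman methyl ketone 6 with bis-MOM aldehyde 7; the MOM groups come off in the same pot (via 8). Ring B is bought and joined last.
2. 6 ⇒ O1–C2 bond of the pyran ring: Markovnikov hydroalkoxylation of the isopropenyl group of lavandulyl acetophenone 5 by its 4'-OH. This is the only ring built in the route.
3. 5 ⇒ aryl–CH2 bond (key bond): visible-light nickel/iridium deoxygenative coupling of aryl iodide 2 with (R)-lavandulol 3 (via adduct 4). The single stereocentre is bought in 3 and never reacts.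
4. 2 ⇒ C–I bond: chelation-directed iodination of bought acetophenone 1 (ring A bought intact).
5. Ring order: ring A (bought) → pyran ring (step 3) → ring B (bought, attached in step 4).

Assumption: (R)-(−)-lavandulol 3 is bought as the single natural enantiomer, and 2,4-bis(methoxymethoxy)benzaldehyde 7 is bought as a catalogue compound (otherwise one step from 2,4-dihydroxybenzaldehyde).

**Step 1**
Reactants: 1 1-(2,4-dihydroxy-6-methoxyphenyl)ethan-1-one
Product: 2 1-(2,4-dihydroxy-3-iodo-6-methoxyphenyl)ethan-1-one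
Conditions: I2 (0.40 equiv), HIO3 (0.20 equiv), EtOH–H2O (4:1), 25 °C, 3 h, dark
Reagents that add atoms: iodine, II; iodic acid, OI(=O)=O
Why: Electrophilic aromatic iodination goes to C3', which lies between both hydroxyl groups and is favoured by the bond fixation of the hydrogen-bonded 2'-hydroxy ketone (as in the 3-iodination of resacetophenone); all iodine is used, water is the only by-product, and the exact 1.0 equivalent of electrophilic iodine limits the 3',5'-diiodide.

**Step 2**
Reactants: 2 1-(2,4-dihydroxy-3-iodo-6-methoxyphenyl)ethan-1-one; 3 (2R)-5-methyl-2-(prop-1-en-2-yl)hex-4-en-1-ol [(R)-lavandulol]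
Product: 5 1-{2,4-dihydroxy-6-methoxy-3-[(2S)-5-methyl-2-(prop-1-en-2-yl)hex-4-en-1-yl]phenyl}ethan-1-one, via lavandulyl benzoxazoline adduct 4 (not isolated)
Conditions: 3 (1.0 equiv), 5,7-di-tert-butyl-3-phenylbenzoxazolium tetrafluoroborate (1.1 equiv), pyridine (1.1 equiv), MTBE, 25 °C, 15 min, filter; then 2 (1.5 equiv), [Ir(ppy)2(dtbbpy)]PF6 (2 mol%), NiBr2(dtbbpy) (15 mol%), quinuclidine (3.0 equiv), phthalimide (0.3 equiv), DMA–MTBE, 450 nm LEDs, 25 °C, 3 h
Reagents that add atoms: none
Why: Proposed new method: adduct 4 is oxidised by the excited iridium photocatalyst, deprotonated by quinuclidine and fragments by β-scission to the primary lavandulyl radical, which is captured by the aryl–nickel species formed by oxidative addition of zerovalent nickel into the C–I bond of 2 and is released by C(sp3)–C(sp2) reductive elimination from trivalent nickel, the C–I bond serving as internal oxidant; the closest known reaction is the NHC-mediated nickel/photoredox deoxygenative arylation of alcohols with aryl bromides, not yet shown for an unprotected, doubly ortho-oxygenated iodophenol (4'-OH carried as its quinuclidinium phenolate, 2'-OH locked in the hydrogen bond to the acetyl group) or for a chiral β-branched homoallylic alcohol whose radical can undergo a 1,2-vinyl shift (countered by the high nickel loading); the radical sits on C1, so the bought C2 stereocentre is untouched and its descriptor changes from R to S only through CIP priorities.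

**Step 3**
Reactants: 5 1-{2,4-dihydroxy-6-methoxy-3-[(2S)-5-methyl-2-(prop-1-en-2-yl)hex-4-en-1-yl]phenyl}ethan-1-one
Product: 6 1-[(3S)-5-hydroxy-7-methoxy-2,2-dimethyl-3-(3-methylbut-2-en-1-yl)-3,4-dihydro-2H-chromen-6-yl]ethan-1-one
Conditions: Co(tBu4-salen) [C32H46CoN2O2, divalent cobalt complex of N,N'-bis(3,5-di-tert-butylsalicylidene)ethane-1,2-diamine] (5 mol%), fac-Ir(ppy)3 (1 mol%), 2,4,6-collidinium triflate (20 mol%), CH2Cl2, 450 nm LEDs, 25 °C, 12 h
Reagents that add atoms: none
Why: Redox-neutral photoredox/cobalt-hydride Markovnikov hydroalkoxylation (Mukaiyama-type hydrogen-atom transfer with radical–polar crossover): the cobalt hydride delivers H• to the accessible 1,1-disubstituted isopropenyl alkene rather than the trisubstituted prenyl alkene, and the oxidised tertiary alkylcobalt is displaced in a 6-exo closure by the free, more acidic 4'-OH (the 2'-OH is tied up by the acetyl group); no stereocentre is formed (C2 is CMe2) and C3 is not involved.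

**Step 4**
Reactants: 6 1-[(3S)-5-hydroxy-7-methoxy-2,2-dimethyl-3-(3-methylbut-2-en-1-yl)-3,4-dihydro-2H-chromen-6-yl]ethan-1-one; 7 2,4-bis(methoxymethoxy)benzaldehyde
Product: 9 (2E)-3-(2,4-dihydroxyphenyl)-1-[(3S)-5-hydroxy-7-methoxy-2,2-dimethyl-3-(3-methylbut-2-en-1-yl)-3,4-dihydro-2H-chromen-6-yl]prop-2-en-1-one, via bis-MOM chalcone 8 (not isolated)
Conditions: 7 (1.2 equiv), KOH (50% aq., 10 equiv), EtOH, 25 °C, 36 h; then MeOH, HCl (to 2 M), 45 °C, 1 h, same pot
Reagents that add atoms: none
Why: Claisen–Schmidt aldol condensation (E1cB dehydration gives the thermodynamic E-enone) followed by acid-catalysed methanolysis of the two MOM acetals; the chroman ether, the prenyl group and the C3 stereocentre are inert to both stages at these temperatures.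

**Compound list**
1 | 1-(2,4-dihydroxy-6-methoxyphenyl)ethan-1-one | CC(=O)c1c(O)cc(O)cc1OC | starting material
2 | 1-(2,4-dihydroxy-3-iodo-6-methoxyphenyl)ethan-1-one | CC(=O)c1c(O)c(I)c(O)cc1OC | intermediate
3 | (2R)-5-methyl-2-(prop-1-en-2-yl)hex-4-en-1-ol, (R)-lavandulol | OC[C@H](CC=C(C)C)C(C)=C | starting material
4 | 5,7-di-tert-butyl-2-{[(2R)-5-methyl-2-(prop-1-en-2-yl)hex-4-en-1-yl]oxy}-3-phenyl-2,3-dihydro-1,3-benzoxazole (epimers at the acetal carbon) | CC(C)(C)c1cc(C(C)(C)C)c2OC(OC[C@H](CC=C(C)C)C(C)=C)N(c3ccccc3)c2c1 | intermediate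
5 | 1-{2,4-dihydroxy-6-methoxy-3-[(2S)-5-methyl-2-(prop-1-en-2-yl)hex-4-en-1-yl]phenyl}ethan-1-one | CC(=O)c1c(O)c(C[C@H](CC=C(C)C)C(C)=C)c(O)cc1OC | intermediate
6 | 1-[(3S)-5-hydroxy-7-methoxy-2,2-dimethyl-3-(3-methylbut-2-en-1-yl)-3,4-dihydro-2H-chromen-6-yl]ethan-1-one | COc1cc2c(c(O)c1C(C)=O)C[C@H](CC=C(C)C)C(C)(C)O2 | intermediate
7 | 2,4-bis(methoxymethoxy)benzaldehyde | O=Cc1ccc(OCOC)cc1OCOC | starting material
8 | (2E)-3-[2,4-bis(methoxymethoxy)phenyl]-1-[(3S)-5-hydroxy-7-methoxy-2,2-dimethyl-3-(3-methylbut-2-en-1-yl)-3,4-dihydro-2H-chromen-6-yl]prop-2-en-1-one | COCOc1ccc(/C=C/C(=O)c2c(OC)cc3c(c2O)C[C@H](CC=C(C)C)C(C)(C)O3)c(OCOC)c1 | intermediate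
9 | (2E)-3-(2,4-dihydroxyphenyl)-1-[(3S)-5-hydroxy-7-methoxy-2,2-dimethyl-3-(3-methylbut-2-en-1-yl)-3,4-dihydro-2H-chromen-6-yl]prop-2-en-1-one | COc1cc2c(c(O)c1C(=O)/C=C/c1ccc(O)cc1O)C[C@H](CC=C(C)C)C(C)(C)O2 | target

**Totals**
Total step count: 4. Longest linear sequence: 4 steps (1 → 2 → 5 → 6 → 9).

**Three steps most likely to fail**

Step 2, the proposed new coupling. The risks are proto-deiodination of 2, slow radical capture at the doubly ortho-oxygenated aryl–nickel, and formation of the 1,2-vinyl-shift isomer. The fallback uses known chemistry, a B-alkyl Suzuki–Miyaura coupling that never generates a free lavandulyl radical. It sets out from 3, which is converted (I2, PPh3, imidazole, CH2Cl2, 0 °C) into (R)-lavandulyl iodide F1. Iodine–lithium exchange (t-BuLi, 2.1 equiv, Et2O, −78 °C) and trapping with B-methoxy-9-BBN give lithium B-methoxy-B-[(R)-lavandulyl]-9-BBN borate F2. This is coupled without isolation with 2 (Pd(dppf)Cl2 5 mol%, aq. K3PO4, DMF, 50 °C; free phenols are tolerated as phenolates) and comes back to the route at 5.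

Step 3, the chemoselective ring closure. The risks are hydrogen-atom transfer to the prenyl alkene, isomerisation of the isopropenyl group to the achiral tetrasubstituted alkene, and closure on the 2'-OH. The fallback replaces the radical manifold by a polar intramolecular oxymercuration–demercuration. It sets out from 5; Hg(OAc)2 (1.05 equiv, THF, 0 °C) gives the 2-(acetoxymercuriomethyl)chroman F3 by attack of the 4'-OH on the mercurinium ion of the more reactive 1,1-disubstituted alkene. NaBH4 in aq. NaOH (0 °C) then replaces mercury by hydrogen and the sequence comes back at 6.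

Step 4, the one-pot condensation and deprotection. In the acid stage the 5-OH can add to the enone to give the flavanone, the ring-B 2-OH can close to a flavylium salt, and HCl can add to the prenyl group. The fallback changes the protecting-group logic so that no acid is needed. It sets out from 6, which is condensed (KOH, EtOH, 25 °C) with 2,4-bis(prop-2-en-1-yloxy)benzaldehyde F4 (made from 2,4-dihydroxybenzaldehyde, allyl bromide and K2CO3 in DMF). The resulting bis-allyl chalcone F5 is isolated. Neutral Tsuji–Trost deallylation (Pd(PPh3)4 5 mol%, N-methylaniline, THF, 25 °C) then comes back at 9.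

**Further compounds**
F1 | step 2 | (3R)-3-(iodomethyl)-2,6-dimethylhepta-1,5-diene, (R)-lavandulyl iodide | IC[C@H](CC=C(C)C)C(C)=C
F2 | step 2 | lithium 9-methoxy-9-[(2R)-5-methyl-2-(prop-1-en-2-yl)hex-4-en-1-yl]-9-borabicyclo[3.3.1]nonan-9-uide | [Li+].CO[B-]1(C[C@H](CC=C(C)C)C(C)=C)C2CCCC1CCC2
F3 | step 3 | 1-[(3S)-2-[(acetoxymercurio)methyl]-5-hydroxy-7-methoxy-2-methyl-3-(3-methylbut-2-en-1-yl)-3,4-dihydro-2H-chromen-6-yl]ethan-1-one (epimers at C2) | COc1cc2c(c(O)c1C(C)=O)C[C@H](CC=C(C)C)C(C)(C[Hg]OC(C)=O)O2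
F4 | step 4 | 2,4-bis(prop-2-en-1-yloxy)benzaldehyde | O=Cc1ccc(OCC=C)cc1OCC=C
F5 | step 4 | (2E)-3-[2,4-bis(prop-2-en-1-yloxy)phenyl]-1-[(3S)-5-hydroxy-7-methoxy-2,2-dimethyl-3-(3-methylbut-2-en-1-yl)-3,4-dihydro-2H-chromen-6-yl]prop-2-en-1-one | C=CCOc1ccc(/C=C/C(=O)c2c(OC)cc3c(c2O)C[C@H](CC=C(C)C)C(C)(C)O3)c(OCC=C)c1
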